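## Analysis of the target

The target 17 is a macrocyclic bis(bibenzyl). Four benzene rings are held in one 19-membered ring by two diaryl ether oxygens (ring A–O–ring B and ring C–O–ring D) and two CH2–CH2 bridges (ring B–ring C and ring D–ring A). Ring A is 1,2,4-trisubstituted, with its hydroxyl ortho to the ether oxygen and para to the bridge carbon. Ring B is 1,3-disubstituted without hydroxyl, ring C is 1,3,4,5-tetrasubstituted with a 3,4-catechol next to the ether carbon C-5, and ring D is 1,4-disubstituted. There is no stereocenter and no double bond, and the large ring should be conformationally mobile, so nothing stereochemical has to be controlled. The sensitive groups are the three phenols, above all the ring C catechol, which oxidises easily to an ortho-quinone and binds metals; they are carried as methyl ethers to the last step. The difficulty lies in placing four differently substituted rings in the right order and in closing a 19-membered ring against oligomerisation. The strategy rests on the ring B–ring C bridge. Its first carbon sits on C-3 of ring B, meta to the ring B ether oxygen, and its second carbon sits on C-1 of ring C, meta to the ring C ether carbon. Because both ends are meta-linked, this bridge can be carried as a C≡C rod with the two ether oxygens on the same side, and the ring B C-3–bridge carbon bond becomes an aryl–alkynyl bond that cross-coupling can form.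

## Retrosynthetic reasoning

**17 to 16.** The three O–H groups of 17 are traced back to O–CH3 groups in the trimethyl ether 16. Methyl is the smallest phenol protecting group, comes with the purchased rings, and is inert to base, hydride and palladium/copper catalysis. The forward reaction has to cleave three aryl methyl ethers without touching the two diaryl ether bonds.

**16 to 15.** The CH2–CH2 bridge between rings B and C is taken back to the triple bond of macrocyclic diarylalkyne 15. Forward, a plain hydrogenation suffices, because no halogen is left in the molecule at that point.

**15 to 14 (key disconnection).** The bond between ring B C-3 and the adjacent alkyne carbon is cut, giving the open-chain iodoalkyne 14. This bridge is chosen and not the other one because both of its rings are meta-linked. A rod placed in the ring D–ring A bridge would lie collinear with the para ether oxygen of ring D and would stretch the rigid segment across most of the ring. The ether bonds are not chosen for ring closure because they are better made early and intermolecularly, where an excess of one partner can be used. The iodide is put on ring B, which is unhindered and not electron-rich, so oxidative addition is fast. The alkyne is put on the electron-rich ring C, where a halide would add slowly. The gain is a ring closure that forms a C–C bond under nearly neutral conditions with only one reactive pair in the molecule. Forward, ring closure has to win over intermolecular coupling and over alkyne dimerisation.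

**14 to 13, 12 and 11.** The ethynyl group of 14 is the one-carbon homologue of aldehyde 13. Aldehyde 13 comes by oxidation from benzylic alcohol 12, and 12 by reduction from methyl ester 11. The ester is the form in which ring C is bought, and it stays inert while the other bridge is built.

**11 to 10, then to 5 and 8.** The ring D–ring A ethano bridge of 11 is taken back to the C=C bond of stilbene 10. This bond is cut between its two carbons into phosphonium salt 5 (through ylide 9) and aldehyde 8. Both halves end in benzylic carbons that are available at the right oxidation level. Forward, the double bond has to be saturated by a method that spares the carbon–iodine bond.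

**5 to 4, 3, then to 1 and 2.** Phosphonium salt 5 comes from benzylic alcohol 4 and this from aldehyde 3. In 3 the ring A–O–ring B ether is cut at the ring B carbon–oxygen bond. Ring B has no activating group for an addition–elimination substitution, so an oxidative copper coupling of phenol 1 with boronic acid 2 is used. The iodine is already in the meta position of 2, so no regiochemical question arises.

**8 to 6 and 7.** The ring C–O–ring D ether of 8 is cut at the ring D carbon. The para formyl group of 7 activates fluoride for displacement by phenol 6 and afterwards serves as the handle for the olefination.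

## Alternatives that were turned down

**Alternative 1: ring closure as an aryl ester, then acyl shift from oxygen to carbon.** The ring C C-1–carbonyl bond of the macrocyclic deoxybenzoin A1 is disconnected. A1 is traced back to the 19-membered aryl ester A2, in which the ring B arylacetic acid acylates the ring C phenol oxygen that lies between the methoxy group and the ring D ether. Forward, a strong acid would promote a para-Fries rearrangement of A2 to A1.
- For it: lactonisation is a dependable ring closure. Both ortho positions of the migrating origin are blocked, so only the para carbon of ring C is open. Ring C needs no carbon substituent at the start, and the shift sets the ring C 4-hydroxyl free.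
- Against it: a para shift cannot be concerted across the ring. It runs through an acylium ion detached from the oxygen, so the macrocycle is open at the moment the C–C bond must form. The acylium can then be caught by ring A ortho to its methoxy group, by ring D, or by another molecule, and an arylacetyl cation can also lose carbon monoxide. The acids needed attack methyl ethers. The ketone of A1 must afterwards be deoxygenated and the remaining methyl ethers cleaved, which makes three finishing operations.
- Comparison: this route is stronger in the reliability of its first ring closure. The chosen route forms the C–C bond in the same event that closes the ring, at a site fixed by the iodide, without acid, and needs two finishing steps.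

**Alternative 2: oxidative phenol coupling between rings C and D.** The ring C carbon–oxygen bond of the ether is disconnected. The open-chain bis-phenol A4 carries a 3,5-dibromo-4-hydroxyphenyl ring C and a 3,5-dichloro-4-hydroxyphenyl ring D. Forward, a trivalent thallium oxidant would oxidise the dibromophenol, the ring D phenol oxygen would add at a bromine-bearing ortho carbon, and a reducing metal would rearomatise with loss of that bromine to give macrocycle A3.
- For it: the route is biomimetic and convergent. The ring-closing bond is a C–O bond made from two free phenols without a prefunctionalised electrophile, and the building blocks are simple halogenated phenols.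
- Against it: A3 keeps a bromine on ring C where the target has a hydroxyl, and two chlorines on ring D where it has hydrogen. Three more operations follow before the ring A methyl ether can be removed: bromine to hydroxyl, reductive removal of both chlorines, and these must be told apart chemoselectively. The oxidant is a stoichiometric toxic heavy metal. Which phenol is oxidised depends only on the difference between bromine and chlorine substitution, and intermolecular coupling competes.
- Comparison: this route is stronger in convergence. The chosen route offers the final oxygenation pattern on ring C from the purchased ester and leaves no halogen to repair after ring closure.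

**Alternative 3: nitro-activated substitution closing the ring A ether.** The ring A carbon–oxygen bond is disconnected. The open chain A6 carries a 3-fluoro-4-nitrophenyl ring A and a free ring B phenol. Forward, a mild base would generate the phenoxide, which displaces the fluoride ortho to the nitro group and gives nitro macrocycle A5.
- For it: intramolecular addition–elimination is among the most reliable macrocyclic ether closures. It tolerates moderate concentration and needs no metal. On ring-closure reliability it is probably stronger than the chosen step.
- Against it: A5 has a nitro group where the target has the ring A hydroxyl. Reduction, diazotisation and hydrolysis are needed, and the diazonium group would sit ortho to an aryloxy substituent, where radical or cationic ring closure onto ring B to a dibenzofuran competes with hydrolysis. With demethylation of ring C this makes four steps after ring closure, against two.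
- Comparison: the chosen route accepts a less secure ring closure. In return it carries the correct oxidation pattern on every ring from the first step and ends with two routine steps.

Key step: step 10

Remark on the chemistry: stilbene 10 is expected as an E/Z mixture and is carried on as such, since step 6 removes the double bond.

## Route

Step 1
Reactants: 1 isovanillin (3-hydroxy-4-methoxybenzaldehyde); 2 3-iodophenylboronic acid
Product: 3 3-(3-iodophenoxy)-4-methoxybenzaldehyde
Conditions: Cu(OAc)2 (2 equiv), pyridine, 4 Å MS, CH2Cl2, open to air, rt
Reagents that add atoms: none
Why: Chan–Lam O-arylation: the phenoxide of 1 and the aryl group of 2 meet on copper and the C–O bond forms by reductive elimination from a high-valent copper aryl phenoxide at room temperature. The carbon–iodine bond and the aldehyde are not touched under these oxidative, ligand-free conditions.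

Step 2
Reactants: 3 3-(3-iodophenoxy)-4-methoxybenzaldehyde
Product: 4 [3-(3-iodophenoxy)-4-methoxyphenyl]methanol
Conditions: NaBH4, MeOH/THF, 0 °C
Reagents that add atoms: none
Why: Hydride reduction of an aryl aldehyde; NaBH4 leaves the aryl iodide and the ethers alone.

Step 3
Reactants: 4 [3-(3-iodophenoxy)-4-methoxyphenyl]methanol
Product: 5 {[3-(3-iodophenoxy)-4-methoxyphenyl]methyl}triphenylphosphonium bromide
Conditions: PPh3·HBr, MeCN, reflux
Reagents that add atoms: triphenylphosphine hydrobromide, [Br-].c1ccc(cc1)[PH+](c1ccccc1)c1ccccc1
Why: Phosphonium salt formation from a benzylic alcohol: HBr ionises the benzylic C–O bond, which the para methoxy group activates, and PPh3 captures the benzylic electrophile. This saves a separate bromination.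

Step 4
Reactants: 6 methyl 3-hydroxy-4,5-dimethoxybenzoate; 7 4-fluorobenzaldehyde
Product: 8 methyl 3-(4-formylphenoxy)-4,5-dimethoxybenzoate
Conditions: K2CO3, DMF, 130 °C
Reagents that add atoms: none
Why: Nucleophilic aromatic substitution (SNAr): the phenoxide of 6 adds at the fluorine-bearing carbon of 7, the para formyl group stabilises the Meisenheimer intermediate, and fluoride leaves. The methyl ester is stable to dry K2CO3.

Step 5
Reactants: 5 {[3-(3-iodophenoxy)-4-methoxyphenyl]methyl}triphenylphosphonium bromide; 8 methyl 3-(4-formylphenoxy)-4,5-dimethoxybenzoate
Product: 10 methyl 3-(4-{2-[3-(3-iodophenoxy)-4-methoxyphenyl]ethenyl}phenoxy)-4,5-dimethoxybenzoate (E/Z mixture), via phosphonium ylide 9 (not isolated)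
Conditions: K2CO3, 18-crown-6 (cat.), CH2Cl2, reflux
Reagents that add atoms: none
Why: Wittig olefination of a semi-stabilised benzylic ylide, generated under mild solid–liquid phase-transfer conditions that touch neither the methyl ester nor the aryl iodide. The E/Z ratio does not matter because the double bond is removed next.

Step 6
Reactants: 10 methyl 3-(4-{2-[3-(3-iodophenoxy)-4-methoxyphenyl]ethenyl}phenoxy)-4,5-dimethoxybenzoate (E/Z mixture)
Product: 11 methyl 3-(4-{2-[3-(3-iodophenoxy)-4-methoxyphenyl]ethyl}phenoxy)-4,5-dimethoxybenzoate
Conditions: TsNHNH2 (excess, in portions), NaOAc, DME/H2O, reflux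
Reagents that add atoms: none
Why: Diimide reduction: diimide from thermal fragmentation of the sulfonyl hydrazide delivers two hydrogens to the C=C bond through a concerted cyclic transition state. Unlike H2 over palladium, it cannot cleave the carbon–iodine bond needed in step 10.

Step 7
Reactants: 11 methyl 3-(4-{2-[3-(3-iodophenoxy)-4-methoxyphenyl]ethyl}phenoxy)-4,5-dimethoxybenzoate
Product: 12 [3-(4-{2-[3-(3-iodophenoxy)-4-methoxyphenyl]ethyl}phenoxy)-4,5-dimethoxyphenyl]methanol
Conditions: i-Bu2AlH, CH2Cl2, −78 → 0 °C; aq. potassium sodium tartrate
Reagents that add atoms: none
Why: Hydride reduction of the methyl ester to the primary benzylic alcohol; i-Bu2AlH at low temperature reduces neither aryl iodides nor diaryl ethers.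

Step 8
Reactants: 12 [3-(4-{2-[3-(3-iodophenoxy)-4-methoxyphenyl]ethyl}phenoxy)-4,5-dimethoxyphenyl]methanol
Product: 13 3-(4-{2-[3-(3-iodophenoxy)-4-methoxyphenyl]ethyl}phenoxy)-4,5-dimethoxybenzaldehyde
Conditions: MnO2 (activated), CH2Cl2, rt
Reagents that add atoms: none
Why: Selective oxidation of a benzylic alcohol on the MnO2 surface; it is neutral and stops at the aldehyde.

Step 9
Reactants: 13 3-(4-{2-[3-(3-iodophenoxy)-4-methoxyphenyl]ethyl}phenoxy)-4,5-dimethoxybenzaldehyde
Product: 14 5-ethynyl-1-(4-{2-[3-(3-iodophenoxy)-4-methoxyphenyl]ethyl}phenoxy)-2,3-dimethoxybenzene
Conditions: dimethyl (1-diazo-2-oxopropyl)phosphonate, K2CO3, MeOH/THF, 0 °C → rt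
Reagents that add atoms: dimethyl (1-diazo-2-oxopropyl)phosphonate (Ohira–Bestmann reagent), COP(=O)(OC)C(=[N+]=[N-])C(C)=O
Why: Seyferth–Gilbert homologation in its Ohira–Bestmann form: methanolysis of the reagent gives the diazomethylphosphonate anion, which adds to the aldehyde and eliminates phosphate to a diazoalkene. Loss of nitrogen and a 1,2-hydrogen shift in the alkylidene carbene give the terminal alkyne; K2CO3 in MeOH does not affect the aryl iodide.

Step 10
Reactants: 14 5-ethynyl-1-(4-{2-[3-(3-iodophenoxy)-4-methoxyphenyl]ethyl}phenoxy)-2,3-dimethoxybenzene
Product: 15 macrocyclic diarylalkyne (ring A methyl ether and ring C dimethyl ether of the target skeleton in which the ring B–ring C bridge is a triple bond)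
Conditions: Pd(PPh3)4 (10 mol %), CuI (20 mol %), Et3N, degassed THF, 60 °C, 14 added by syringe pump (final concentration about 1 mM), argon
Reagents that add atoms: none
Why: This is a Sonogashira coupling run intramolecularly: zerovalent palladium inserts into the ring B carbon–iodine bond of 14, CuI and Et3N turn the ring C ethynyl group into its copper acetylide, transmetalation gives an aryl(alkynyl)palladium species, and reductive elimination forms the bond between ring B C-3 and the alkyne carbon. The closest known reaction type is the Sonogashira macrocyclisation of an aryl iodide that carries a remote terminal arylalkyne. The single new ring is 19-membered; it closes end to end through a 20-membered palladacycle and keeps the triple bond inside the ring. No stereocenter is formed. The step needs ring closure to outrun intermolecular coupling and oxidative alkyne dimerisation; slow addition keeps the concentration of free substrate far below that of the catalyst, and exclusion of oxygen removes the oxidant that Glaser coupling requires. In the substrate, the unhindered and not electron-rich ring B iodide adds quickly to palladium while the electron-rich ring C carries the nucleophilic partner. Because both rings at the rod are meta-linked, their ether oxygens can point to the same side, where the flexible ring A–CH2CH2–ring D segment bridges them. Only one carbon–iodine bond and one terminal alkyne are present, so no site selectivity is required.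

Step 11
Reactants: 15 macrocyclic diarylalkyne
Product: 16 tri-O-methyl ether of the target (saturated macrocycle with OMe on ring A and two OMe on ring C)
Conditions: H2 (1 atm), Pd/C, EtOAc/MeOH, rt
Reagents that add atoms: none
Why: Heterogeneous catalytic hydrogenation of the diarylalkyne to the CH2–CH2 bridge. Diaryl and methyl aryl ethers are not hydrogenolysed, and no halogen is left to be lost.

Step 12
Reactants: 16 tri-O-methyl ether of the target
Product: 17 target CNP0495401.0 (ring A phenol and ring C catechol)
Conditions: BBr3, CH2Cl2, −78 °C → rt; then H2O
Reagents that add atoms: none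
Why: Lewis-acid ether cleavage: BBr3 coordinates each methoxy oxygen and bromide attacks the methyl carbon in an SN2 step, while the diaryl ether oxygens have no such carbon and survive. Aqueous work-up hydrolyses the aryl borates to the three phenols.

## Compound list

1 | isovanillin (3-hydroxy-4-methoxybenzaldehyde) | COc1ccc(C=O)cc1O | starting material
2 | 3-iodophenylboronic acid | OB(O)c1cccc(I)c1 | starting material
3 | 3-(3-iodophenoxy)-4-methoxybenzaldehyde | COc1ccc(C=O)cc1Oc1cccc(I)c1 | intermediate
4 | [3-(3-iodophenoxy)-4-methoxyphenyl]methanol | COc1ccc(CO)cc1Oc1cccc(I)c1 | intermediate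
5 | {[3-(3-iodophenoxy)-4-methoxyphenyl]methyl}triphenylphosphonium bromide | COc1ccc(C[P+](c2ccccc2)(c2ccccc2)c2ccccc2)cc1Oc1cccc(I)c1.[Br-] | intermediate
6 | methyl 3-hydroxy-4,5-dimethoxybenzoate | COC(=O)c1cc(O)c(OC)c(OC)c1 | starting material
7 | 4-fluorobenzaldehyde | O=Cc1ccc(F)cc1 | starting material
8 | methyl 3-(4-formylphenoxy)-4,5-dimethoxybenzoate | COC(=O)c1cc(OC)c(OC)c(c1)Oc1ccc(C=O)cc1 | intermediate
9 | [3-(3-iodophenoxy)-4-methoxybenzylidene]triphenylphosphorane (ylide) | COc1ccc(C=P(c2ccccc2)(c2ccccc2)c2ccccc2)cc1Oc1cccc(I)c1 | intermediate (not isolated)
10 | methyl 3-(4-{2-[3-(3-iodophenoxy)-4-methoxyphenyl]ethenyl}phenoxy)-4,5-dimethoxybenzoate, E/Z mixture | COC(=O)c1cc(OC)c(OC)c(c1)Oc1ccc(C=Cc2ccc(OC)c(c2)Oc2cccc(I)c2)cc1 | intermediate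
11 | methyl 3-(4-{2-[3-(3-iodophenoxy)-4-methoxyphenyl]ethyl}phenoxy)-4,5-dimethoxybenzoate | COC(=O)c1cc(OC)c(OC)c(c1)Oc1ccc(CCc2ccc(OC)c(c2)Oc2cccc(I)c2)cc1 | intermediate
12 | [3-(4-{2-[3-(3-iodophenoxy)-4-methoxyphenyl]ethyl}phenoxy)-4,5-dimethoxyphenyl]methanol | OCc1cc(OC)c(OC)c(c1)Oc1ccc(CCc2ccc(OC)c(c2)Oc2cccc(I)c2)cc1 | intermediate
13 | 3-(4-{2-[3-(3-iodophenoxy)-4-methoxyphenyl]ethyl}phenoxy)-4,5-dimethoxybenzaldehyde | O=Cc1cc(OC)c(OC)c(c1)Oc1ccc(CCc2ccc(OC)c(c2)Oc2cccc(I)c2)cc1 | intermediate
14 | 5-ethynyl-1-(4-{2-[3-(3-iodophenoxy)-4-methoxyphenyl]ethyl}phenoxy)-2,3-dimethoxybenzene | C#Cc1cc(OC)c(OC)c(c1)Oc1ccc(cc1)CCc1ccc(OC)c(c1)Oc1cccc(I)c1 | intermediate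
15 | macrocyclic diarylalkyne, tri-O-methyl skeleton with C≡C between rings B and C | COc1ccc2cc1Oc1cccc(c1)C#Cc1cc(OC)c(OC)c(c1)Oc1ccc(cc1)CC2 | intermediate
16 | tri-O-methyl ether of the target | COc1ccc2cc1Oc1cccc(c1)CCc1cc(OC)c(OC)c(c1)Oc1ccc(cc1)CC2 | intermediate
17 | CNP0495401.0 | Oc1ccc2cc1Oc1cccc(c1)CCc1cc(O)c(O)c(c1)Oc1ccc(cc1)CC2 | target

## Step count and risk

Total step count: 12. Longest linear sequence: 11 steps (steps 1 to 3 and 5 to 12; step 4 is the only branch).

**Step 10 (key step).** Intermolecular coupling to cyclic dimers and oligomers, and oxidative homocoupling of the terminal alkyne, may overtake ring closure. The chain has to fold so that a linear aryl–C≡C–aryl unit can form inside a 19-membered ring, and some strain in the reductive elimination is to be expected. The fallback sets out from aldehyde 13 and comes back at 16. Methylenation of 13 (Ph3PCH3Br, KOt-Bu, THF, 0 °C) should give 5-ethenyl-1-(4-{2-[3-(3-iodophenoxy)-4-methoxyphenyl]ethyl}phenoxy)-2,3-dimethoxybenzene F1. Hydroboration of F1 with 9-borabicyclo[3.3.1]nonane (THF, rt) at the terminal carbon should give the B-alkyl-9-borabicyclo[3.3.1]nonane F2, which is not isolated. Its solution is added slowly to Pd(dppf)Cl2 and aqueous K3PO4 in THF/DMF at 60 °C under dilution. This intramolecular B-alkyl Suzuki–Miyaura coupling forms the same ring B C-3–bridge carbon bond, but through a flexible sp3 chain and with no alkyne to dimerise. It delivers 16 directly, so step 11 is not needed.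

**Step 6.** Incomplete transfer of hydrogen is the likely failure. Diimide disproportionates faster than it reduces a 1,2-diarylethene, the E isomer in particular, and forcing the reaction prolongs exposure of the ester to hot aqueous acetate. The fallback moves the saturation to a stage without iodine; it sets out from aldehyde 8 and comes back at 11. Commercial [3-(benzyloxy)-4-methoxyphenyl]methanol F3 is heated with PPh3·HBr in MeCN to give {[3-(benzyloxy)-4-methoxyphenyl]methyl}triphenylphosphonium bromide F4. With K2CO3 and 18-crown-6 in CH2Cl2, F4 gives [3-(benzyloxy)-4-methoxybenzylidene]triphenylphosphorane F5 in the flask, which reacts with 8 to give methyl 3-(4-{2-[3-(benzyloxy)-4-methoxyphenyl]ethenyl}phenoxy)-4,5-dimethoxybenzoate F6. Hydrogenation of F6 (H2, Pd/C, EtOAc/MeOH) saturates the double bond and removes the benzyl group in one operation, giving methyl 3-(4-{2-[3-hydroxy-4-methoxyphenyl]ethyl}phenoxy)-4,5-dimethoxybenzoate F7. Chan–Lam coupling of phenol F7 with 2 under the conditions of step 1 then gives 11. Steps 1 to 3 and 5 are bypassed.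

**Step 1.** Protodeboronation and oxidative homocoupling of the boronic acid may consume 2 faster than the ortho-methoxy phenol is arylated, so that conversion of 1 stalls. The fallback reverses the roles of the partners; it sets out from 1 and comes back at 3. Ullmann-type O-arylation of 1 with a threefold excess of 1,3-diiodobenzene (CuI, picolinic acid, K3PO4, DMSO, 85 °C) uses the aryl iodide as electrophile. The excess holds back double arylation, and the unreacted diiodide is recovered. This detour makes no new compound (F0).

## Further compounds

F1 | step 10 | 5-ethenyl-1-(4-{2-[3-(3-iodophenoxy)-4-methoxyphenyl]ethyl}phenoxy)-2,3-dimethoxybenzene | C=Cc1cc(OC)c(OC)c(c1)Oc1ccc(cc1)CCc1ccc(OC)c(c1)Oc1cccc(I)c1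
F2 | step 10 | 9-{2-[3-(4-{2-[3-(3-iodophenoxy)-4-methoxyphenyl]ethyl}phenoxy)-4,5-dimethoxyphenyl]ethyl}-9-borabicyclo[3.3.1]nonane | COc1ccc(CCc2ccc(Oc3cc(CCB4C5CCCC4CCC5)cc(OC)c3OC)cc2)cc1Oc1cccc(I)c1
F3 | step 6 | [3-(benzyloxy)-4-methoxyphenyl]methanol | COc1ccc(CO)cc1OCc1ccccc1
F4 | step 6 | {[3-(benzyloxy)-4-methoxyphenyl]methyl}triphenylphosphonium bromide | COc1ccc(C[P+](c2ccccc2)(c2ccccc2)c2ccccc2)cc1OCc1ccccc1.[Br-]
F5 | step 6 | [3-(benzyloxy)-4-methoxybenzylidene]triphenylphosphorane | COc1ccc(C=P(c2ccccc2)(c2ccccc2)c2ccccc2)cc1OCc1ccccc1
F6 | step 6 | methyl 3-(4-{2-[3-(benzyloxy)-4-methoxyphenyl]ethenyl}phenoxy)-4,5-dimethoxybenzoate, E/Z mixture | COC(=O)c1cc(OC)c(OC)c(c1)Oc1ccc(C=Cc2ccc(OC)c(OCc3ccccc3)c2)cc1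
F7 | step 6 | methyl 3-(4-{2-[3-hydroxy-4-methoxyphenyl]ethyl}phenoxy)-4,5-dimethoxybenzoate | COC(=O)c1cc(OC)c(OC)c(c1)Oc1ccc(CCc2ccc(OC)c(O)c2)cc1
F0 | step 1 | none | none
A1 | alternative 1 | macrocyclic deoxybenzoin with free ring C hydroxyl para to the ketone | COc1ccc2cc1Oc1cccc(c1)CC(=O)c1cc(OC)c(O)c(c1)Oc1ccc(cc1)CC2
A2 | alternative 1 | macrocyclic aryl ester of the ring B arylacetic acid with the ring C phenol oxygen | COc1ccc2cc1Oc1cccc(c1)CC(=O)Oc1c(OC)cccc1Oc1ccc(cc1)CC2
A3 | alternative 2 | macrocycle with one bromine on ring C and two chlorines on ring D | COc1ccc2cc1Oc1cccc(c1)CCc1cc(Br)c(O)c(c1)Oc1c(Cl)cc(cc1Cl)CC2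
A4 | alternative 2 | open-chain bis-phenol with 3,5-dibromo-4-hydroxyphenyl ring C and 3,5-dichloro-4-hydroxyphenyl ring D | COc1ccc(CCc2cc(Cl)c(O)c(Cl)c2)cc1Oc1cccc(CCc2cc(Br)c(O)c(Br)c2)c1
A5 | alternative 3 | macrocycle with nitro in place of the ring A hydroxyl and ring C as dimethyl ether | [O-][N+](=O)c1ccc2cc1Oc1cccc(c1)CCc1cc(OC)c(OC)c(c1)Oc1ccc(cc1)CC2
A6 | alternative 3 | open-chain 3-fluoro-4-nitrophenyl ring A compound with free ring B phenol | [O-][N+](=O)c1ccc(CCc2ccc(Oc3cc(CCc4cccc(O)c4)cc(OC)c3OC)cc2)cc1F
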